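Numbering: C1=C2 vinyl; C3–C7 the oxane carbons (O joins C3 and C7, Br on C6); C8–C9 the ethylene link; ring A is the cyclohexane C10–C15 (C11 carbinol, C14 CHBr, C15 CMe2).
Cuts, in retrosynthetic order: O–C3 and C6–Br of the oxane (two epoxide openings), C7–C8 (B-alkyl Suzuki coupling), then C10–C11 and O–C9 together (aldol-lactonisation of an acyclic bromo keto acid).
Enabling feature: on ring A the axial C11 oxygen is cis to the C9 carbon on C10, so O–C11–C10–C9 is a masked cis-fused oxetan-2-one. With C9 at the carboxyl level, one step closes the cyclohexane and the β-lactone and makes the cis relation compulsory.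
Forward: 3,3-dimethylglutaric anhydride → C9–C15 bromo keto acid → ring A with β-lactone → lactone reduced and C9 methylenated (adds C8) → coupling with a C1–C7 vinyl iodide from geranyl acetate → oxane closed last.
Stereochemistry: C14 comes from enamine-catalysed α-bromination. C10 and C11 come from the key step (isothiourea face selection matched with the Br-equatorial chair, cis fusion). C7 and C6 come from Shi epoxidation and invertive bromide opening. C3 comes from Sharpless epoxidation and invertive 6-exo opening by the C7 hydroxyl.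

Key step: step 9

Assumption: the sense of induction of the two organocatalysts ((S)-prolinol silyl ether giving (S)-5, (R)-HBTM giving 10R) is derived from their accepted shielding models. Both antipodes of each are commercial, so the choice can be reversed without changing the route.

Step 1
Reactants: 1 3,3-dimethylglutaric anhydride
Product: 2 5-tert-butoxy-3,3-dimethyl-5-oxopentanoic acid
Conditions: t-BuOH, DMAP (cat.), toluene, 100 °C
Reagents that add atoms: tert-butanol, CC(C)(C)O
Why: DMAP-catalysed alcoholysis of a symmetrical cyclic anhydride gives the half ester, and the tert-butyl group is chosen because it resists lactonisation and Grignard attack later and leaves under acid, so the γ-bromo acid never meets base.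

Step 2
Reactants: 2 5-tert-butoxy-3,3-dimethyl-5-oxopentanoic acid
Product: 3 tert-butyl 5-hydroxy-3,3-dimethylpentanoate
Conditions: BH3·SMe2, THF, 0 °C to rt; MeOH
Reagents that add atoms: none
Why: Borane reduces a carboxylic acid chemoselectively in the presence of an ester.

Step 3
Reactants: 3 tert-butyl 5-hydroxy-3,3-dimethylpentanoate
Product: 4 tert-butyl 3,3-dimethyl-5-oxopentanoate
Conditions: TEMPO (cat.), PhI(OAc)2, CH2Cl2, rt
Reagents that add atoms: none
Why: Oxoammonium (TEMPO) oxidation of an unhindered primary alcohol stops at the aldehyde under anhydrous conditions.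

Step 4
Reactants: 4 tert-butyl 3,3-dimethyl-5-oxopentanoate
Product: 6 tert-butyl (4S)-4-bromo-5-hydroxy-3,3-dimethylpentanoate, via bromo aldehyde 5 (not isolated)
Conditions: (S)-2-{bis[3,5-bis(trifluoromethyl)phenyl](trimethylsilyloxy)methyl}pyrrolidine (10 mol %), 4,4-dibromo-2,6-di-tert-butylcyclohexa-2,5-dienone, PhCO2H (cat.), CH2Cl2–pentane, −40 °C; then NaBH4, MeOH, −40 to 0 °C
Reagents that add atoms: 4,4-dibromo-2,6-di-tert-butylcyclohexa-2,5-dien-1-one, CC(C)(C)C1=CC(Br)(Br)C=C(C(C)(C)C)C1=O
Why: In this enamine-catalysed α-bromination the (E)-anti enamine is brominated on the face remote from the diaryl(silyloxy)methyl group, which sets C14 (S here, the spatial arrangement of 14R in the target), and immediate borohydride reduction should forestall racemisation.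

Step 5
Reactants: 6 tert-butyl (4S)-4-bromo-5-hydroxy-3,3-dimethylpentanoate
Product: 7 tert-butyl (4S)-4-bromo-3,3-dimethyl-5-(trifluoromethylsulfonyloxy)pentanoate
Conditions: Tf2O, 2,6-lutidine, CH2Cl2, −78 °C; cold short silica plug, used at once
Reagents that add atoms: trifluoromethanesulfonic anhydride, O=S(=O)(OS(=O)(=O)C(F)(F)F)C(F)(F)F
Why: O-sulfonylation of the primary alcohol with a hindered base does not touch C14, and the low temperature holds back participation by bromine or the ester carbonyl.

Step 6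
Reactants: 7 tert-butyl (4S)-4-bromo-3,3-dimethyl-5-(trifluoromethylsulfonyloxy)pentanoate; 8 2-methylallylmagnesium chloride
Product: 9 tert-butyl (4R)-4-bromo-3,3,7-trimethyloct-7-enoate
Conditions: 8 (1.5 equiv), Et2O–THF, −78 to −30 °C, no copper salt
Reagents that add atoms: none
Why: SN2 displacement of the primary triflate by the allylic Grignard reagent forms C12–C13 while the neopentyl C14–Br bond and the tert-butyl ester stay inert, and the descriptor changes to R through ligand priorities only.

Step 7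
Reactants: 9 tert-butyl (4R)-4-bromo-3,3,7-trimethyloct-7-enoate
Product: 11 tert-butyl (4R)-4-bromo-3,3-dimethyl-7-oxooctanoate, via secondary ozonide 10 (not isolated)
Conditions: O3, CH2Cl2, −78 °C; Me2S, −78 °C to rt
Reagents that add atoms: ozone, [O-][O+]=O
Why: Ozonolysis of the 1,1-disubstituted alkene with reductive work-up unmasks the C11 methyl ketone without affecting bromide or ester.

Step 8
Reactants: 11 tert-butyl (4R)-4-bromo-3,3-dimethyl-7-oxooctanoate
Product: 12 (4R)-4-bromo-3,3-dimethyl-7-oxooctanoic acid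
Conditions: CF3CO2H–CH2Cl2 (1:4), 0 °C to rt; used directly
Reagents that add atoms: none
Why: Acidolysis of the tert-butyl ester frees the acid in protonated form, so no carboxylate is present that could displace the γ-bromide.

Step 9
Reactants: 12 (4R)-4-bromo-3,3-dimethyl-7-oxooctanoic acid
Product: 14 (1R,3R,6S)-3-bromo-2,2,6-trimethyl-7-oxabicyclo[4.2.0]octan-8-one, via tosyl mixed anhydride 13 (not isolated)
Conditions: (R)-2-phenyl-3,4-dihydro-2H-benzo[4,5]thiazolo[3,2-a]pyrimidine [(R)-HBTM, 20 mol %], TsCl (1.25 equiv), LiCl (1 equiv), i-Pr2NEt (4 equiv), CH2Cl2, rt, 12 added by syringe pump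
Reagents that add atoms: none
Why: TsCl turns 12 into the mixed anhydride 13, the isothiourea nitrogen takes over the acyl group, and i-Pr2NEt removes a C10 proton to give a (Z)-ammonium enolate held planar by the O···S contact, which is the mechanism of the nucleophile-catalysed aldol-lactonisation known for keto acids. C10 then adds to the LiCl-activated C11 ketone through a chair (6-(enolexo)-exo-trig closure of the cyclohexane C10–C15), and the C11 alkoxide attacks the acylammonium carbon C9 (4-exo-trig closure of the oxetan-2-one), which releases the catalyst. C10 is fixed by the enolate face left open by the pseudo-axial phenyl group of (R)-HBTM, and this choice is matched with the chair that keeps the resident C14–Br bond equatorial, so that C9 becomes equatorial and cis to bromine. C11 is fixed by the ketone orientation in that chair, methyl equatorial to escape the axial C15 methyl and oxygen axial next to C9, and only this cis aldolate can reach C9, whereas a trans aldolate can only revert. The step needs diastereoselection relative to C14 and chemoselection for aldol addition over displacement of bromide by C10 (3-exo-tet) or by the carboxylate (5-exo-tet); the neopentyl position of C14–Br, the low nucleophilicity of an ammonium enolate toward alkyl halides and the slow addition of 12 to pre-mixed TsCl and base should secure this.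

Step 10
Reactants: 14 (1R,3R,6S)-3-bromo-2,2,6-trimethyl-7-oxabicyclo[4.2.0]octan-8-one
Product: 15 (1S,2S,4R)-4-bromo-2-(hydroxymethyl)-1,3,3-trimethylcyclohexan-1-ol
Conditions: LiBH4, Et2O–THF, 0 °C; aq. NH4Cl
Reagents that add atoms: none
Why: Hydride reduction of the strained lactone proceeds by acyl–oxygen cleavage, so C10, C11 and C14 are untouched, and neither alkoxide can reach the rear of C14–Br because both lie on the same ring face as bromine.

Step 11
Reactants: 15 (1S,2S,4R)-4-bromo-2-(hydroxymethyl)-1,3,3-trimethylcyclohexan-1-ol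
Product: 16 (1R,3R,6S)-3-bromo-6-hydroxy-2,2,6-trimethylcyclohexane-1-carbaldehyde
Conditions: Dess–Martin periodinane, CH2Cl2, 0 °C to rt
Reagents that add atoms: none
Why: Dess–Martin oxidation acts only on the primary alcohol under neutral conditions, and the equatorial formyl group at C10 is the thermodynamically preferred epimer.

Step 12
Reactants: 16 (1R,3R,6S)-3-bromo-6-hydroxy-2,2,6-trimethylcyclohexane-1-carbaldehyde
Product: 17 (1R,3R,6S)-3-bromo-2,2,6-trimethyl-6-(triethylsilyloxy)cyclohexane-1-carbaldehyde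
Conditions: Et3SiOTf, 2,6-lutidine, CH2Cl2, −78 to 0 °C
Reagents that add atoms: triethylsilyl trifluoromethanesulfonate, CC[Si](CC)(CC)OS(=O)(=O)C(F)(F)F
Why: Silyl triflate silylation of the hindered tertiary alcohol blocks retro-aldol cleavage in the Wittig step and later keeps the C11 oxygen from attacking C7 of the C6–C7 epoxide.

Step 13
Reactants: 17 (1R,3R,6S)-3-bromo-2,2,6-trimethyl-6-(triethylsilyloxy)cyclohexane-1-carbaldehyde
Product: 18 {[(1S,2R,4R)-4-bromo-2-ethenyl-1,3,3-trimethylcyclohexyl]oxy}triethylsilane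
Conditions: Ph3PCH3Br, KN(SiMe3)2, THF, 0 °C; then 17, −78 °C to rt
Reagents that add atoms: methyltriphenylphosphonium bromide, C[P+](c1ccccc1)(c1ccccc1)c1ccccc1.[Br-]
Why: Wittig methylenation adds C8, and the equatorial C14–Br bond has no antiperiplanar hydrogen, so E2 loss of HBr by the ylide is disfavoured.

Step 14
Reactants: 19 geranyl acetate
Product: 21 (2E)-3-methyl-6-oxohex-2-en-1-yl acetate, via secondary ozonide 20 (not isolated)
Conditions: O3 (1 equiv, dye end point), CH2Cl2, −78 °C; Me2S
Reagents that add atoms: ozone, [O-][O+]=O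
Why: In this chemoselective ozonolysis ozone prefers the electron-rich C6=C7 bond over the acetate-deactivated C2=C3 bond, whose E geometry is kept.

Step 15
Reactants: 21 (2E)-3-methyl-6-oxohex-2-en-1-yl acetate
Product: 22 (2E)-3-methylhept-2-en-6-yn-1-ol
Conditions: dimethyl (1-diazo-2-oxopropyl)phosphonate, K2CO3, MeOH, 0 °C to rt
Reagents that add atoms: dimethyl (1-diazo-2-oxopropyl)phosphonate, COP(=O)(OC)C(=[N+]=[N-])C(C)=O
Why: Seyferth–Gilbert homologation in the Ohira–Bestmann variant turns the C6 aldehyde into the C6≡C7 alkyne, and the same carbonate–methanol medium removes the acetate.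

Step 16
Reactants: 22 (2E)-3-methylhept-2-en-6-yn-1-ol
Product: 24 (2E)-3-methyloct-2-en-6-yn-1-ol, via dilithio alkynolate 23 (not isolated)
Conditions: n-BuLi (2.1 equiv), THF, −78 to 0 °C; MeI (1.1 equiv), 0 °C to rt
Reagents that add atoms: iodomethane, CI
Why: In this acetylide alkylation only the carbon terminus of the O,C-dianion is nucleophilic enough toward MeI in THF, which installs the future C7 methyl group.

Step 17
Reactants: 24 (2E)-3-methyloct-2-en-6-yn-1-ol
Product: 26 (2E,6E)-7-iodo-3-methylocta-2,6-dien-1-ol, via alkenylzirconocene 25 (not isolated)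
Conditions: Cp2Zr(H)Cl (3 equiv), THF, rt to 40 °C, dark; I2, −78 to 0 °C
Reagents that add atoms: iodine, II
Why: Hydrozirconation–iodination adds H and Zr syn, excess hydride equilibrates zirconium to the less hindered methyl-bearing carbon C7, and iodinolysis with retention gives the E iodide.

Step 18
Reactants: 26 (2E,6E)-7-iodo-3-methylocta-2,6-dien-1-ol
Product: 27 (2E,6E)-7-iodo-3-methylocta-2,6-dien-1-yl acetate
Conditions: Ac2O, pyridine, DMAP (cat.), CH2Cl2, 0 °C
Reagents that add atoms: acetic anhydride, CC(=O)OC(C)=O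
Why: Acylation reinstates the allylic acetate that will deactivate C2=C3 in the epoxidation of step 20.

Step 19
Reactants: 18 {[(1S,2R,4R)-4-bromo-2-ethenyl-1,3,3-trimethylcyclohexyl]oxy}triethylsilane; 27 (2E,6E)-7-iodo-3-methylocta-2,6-dien-1-yl acetate
Product: 29 (2E,6E)-9-[(1R,3R,6S)-3-bromo-2,2,6-trimethyl-6-(triethylsilyloxy)cyclohexyl]-3,7-dimethylnona-2,6-dien-1-yl acetate, via B-alkyl-9-BBN 28 (not isolated)
Conditions: 18, 9-BBN-H, THF, rt to 40 °C; then 27, Pd(dppf)Cl2 (5 mol %), AsPh3, Cs2CO3, DMF–H2O, rt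
Reagents that add atoms: none
Why: Anti-Markovnikov hydroboration puts boron on C8 and the B-alkyl Suzuki–Miyaura coupling joins C8 to C7 with retention of the E geometry, since zerovalent palladium inserts into the vinyl iodide at room temperature far faster than into the allylic acetate or the hindered secondary bromide.

Step 20
Reactants: 29 (2E,6E)-9-[(1R,3R,6S)-3-bromo-2,2,6-trimethyl-6-(triethylsilyloxy)cyclohexyl]-3,7-dimethylnona-2,6-dien-1-yl acetate
Product: 30 (2E)-5-[(2S,3S)-3-{2-[(1R,3R,6S)-3-bromo-2,2,6-trimethyl-6-(triethylsilyloxy)cyclohexyl]ethyl}-3-methyloxiran-2-yl]-3-methylpent-2-en-1-yl acetate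
Conditions: L-fructose-derived 1,2:4,5-di-O-isopropylidene-2,3-hexodiulo-2,6-pyranose (0.3 equiv), Oxone (2KHSO5·KHSO4·K2SO4), K2CO3, Bu4NHSO4, Na2B4O7–Na2EDTA buffer, MeCN–CH2(OMe)2–H2O, 0 °C
Reagents that add atoms: potassium peroxymonosulfate, [K+].[O-]S(=O)(=O)OO
Why: In the Shi epoxidation the chiral dioxirane attacks the electron-rich C6=C7 bond through the spiro transition state and sets 6S,7S by reagent control, while C2=C3 is deactivated by the allylic acetate.

Step 21
Reactants: 30 (6S,7S)-epoxy acetate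
Product: 31 (2E)-5-[(2S,3S)-3-{2-[(1R,3R,6S)-3-bromo-2,2,6-trimethyl-6-(triethylsilyloxy)cyclohexyl]ethyl}-3-methyloxiran-2-yl]-3-methylpent-2-en-1-ol
Conditions: K2CO3 (cat.), MeOH, 0 °C
Reagents that add atoms: none
Why: Base-catalysed transesterification frees the C1 hydroxyl while the molecule still carries a base-stable epoxide and not yet a base-labile bromohydrin.

Step 22
Reactants: 31 (6S,7S)-epoxy allylic alcohol
Product: 32 (2E,6R,7S)-6-bromo-9-[(1R,3R,6S)-3-bromo-2,2,6-trimethyl-6-(triethylsilyloxy)cyclohexyl]-3,7-dimethylnon-2-ene-1,7-diol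
Conditions: Li2NiBr4, THF, 0 °C to rt; pH 7 phosphate buffer
Reagents that add atoms: dilithium tetrabromonickelate, [Li+].[Li+].[Ni+2].[Br-].[Br-].[Br-].[Br-]
Why: In this halohydrin formation soft bromide opens the epoxide by SN2 attack at the less substituted C6, which inverts it to 6R and leaves the C7–O bond, hence 7S, untouched.

Step 23
Reactants: 32 (6R,7S)-bromohydrin allylic alcohol
Product: 33 (2R,3R,6R,7S)-6-bromo-9-[(1R,3R,6S)-3-bromo-2,2,6-trimethyl-6-(triethylsilyloxy)cyclohexyl]-2,3-epoxy-3,7-dimethylnonane-1,7-diol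
Conditions: Ti(OiPr)4 (10 mol %), D-(−)-diethyl tartrate (12 mol %), t-BuOOH, 4 Å MS, CH2Cl2, −20 °C
Reagents that add atoms: tert-butyl hydroperoxide, CC(C)(C)OO
Why: Sharpless asymmetric epoxidation of the E allylic alcohol with D-(−)-tartrate gives the 2R,3R epoxide by reagent control, and no other alkene remains in the substrate.

Step 24
Reactants: 33 (2R,3R)-epoxy alcohol
Product: 34 (1R)-1-[(2S,5R,6S)-5-bromo-6-{2-[(1R,3R,6S)-3-bromo-2,2,6-trimethyl-6-(triethylsilyloxy)cyclohexyl]ethyl}-2,6-dimethyloxan-2-yl]ethane-1,2-diol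
Conditions: (+)-camphor-10-sulfonic acid (10 mol %), CH2Cl2, 0 °C to rt
Reagents that add atoms: none
Why: Acid-catalysed 6-exo-tet opening of the epoxide at its tertiary carbon by the C7 hydroxyl, a stereospecific closure known for 2,2,6,6-tetrasubstituted oxanes, inverts C3 to the required S configuration with the two ring methyl groups cis.

Step 25
Reactants: 34 oxanyl 1,2-diol
Product: 35 {[(1S,2R,4R)-4-bromo-2-{2-[(2S,3R,6S)-3-bromo-6-ethenyl-2,6-dimethyloxan-2-yl]ethyl}-1,3,3-trimethylcyclohexyl]oxy}triethylsilane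
Conditions: PPh3, imidazole, I2, toluene, 80 °C
Reagents that add atoms: none
Why: In the Garegg–Samuelsson deoxygenation the primary hydroxyl becomes an iodide and the secondary one an oxyphosphonium ion, and iodide-induced elimination gives the C1=C2 vinyl group without touching C3 or the two neopentyl-type bromides.

Step 26
Reactants: 35 triethylsilyl ether of the target
Product: 36 (1S,2R,4R)-4-bromo-2-{2-[(2S,3R,6S)-3-bromo-6-ethenyl-2,6-dimethyloxan-2-yl]ethyl}-1,3,3-trimethylcyclohexan-1-ol (CNP0244533.1)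
Conditions: HF·pyridine, pyridine–THF, 0 °C to rt
Reagents that add atoms: none
Why: Fluoride-driven silyl ether cleavage in a buffered, non-basic medium avoids loss of HBr and ionisation of the tertiary allylic ether, so all six stereocentres stay as set.

Compound list
1 | 3,3-dimethylglutaric anhydride | CC1(C)CC(=O)OC(=O)C1 | starting material
2 | 5-tert-butoxy-3,3-dimethyl-5-oxopentanoic acid | CC(C)(C)OC(=O)CC(C)(C)CC(=O)O | intermediate
3 | tert-butyl 5-hydroxy-3,3-dimethylpentanoate | CC(C)(C)OC(=O)CC(C)(C)CCO | intermediate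
4 | tert-butyl 3,3-dimethyl-5-oxopentanoate | CC(C)(C)OC(=O)CC(C)(C)CC=O | intermediate
5 | tert-butyl (4S)-4-bromo-3,3-dimethyl-5-oxopentanoate (not isolated) | CC(C)(C)OC(=O)CC(C)(C)[C@H](Br)C=O | intermediate
6 | tert-butyl (4S)-4-bromo-5-hydroxy-3,3-dimethylpentanoate | CC(C)(C)OC(=O)CC(C)(C)[C@H](Br)CO | intermediate
7 | tert-butyl (4S)-4-bromo-3,3-dimethyl-5-(trifluoromethylsulfonyloxy)pentanoate | CC(C)(C)OC(=O)CC(C)(C)[C@H](Br)COS(=O)(=O)C(F)(F)F | intermediate
8 | 2-methylallylmagnesium chloride (commercial THF solution) | CC(=C)C[Mg]Cl | starting material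
9 | tert-butyl (4R)-4-bromo-3,3,7-trimethyloct-7-enoate | CC(C)(C)OC(=O)CC(C)(C)[C@H](Br)CCC(C)=C | intermediate
10 | secondary ozonide of 9 (not isolated) | CC(C)(C)OC(=O)CC(C)(C)[C@H](Br)CCC1(C)OCOO1 | intermediate
11 | tert-butyl (4R)-4-bromo-3,3-dimethyl-7-oxooctanoate | CC(C)(C)OC(=O)CC(C)(C)[C@H](Br)CCC(C)=O | intermediate
12 | (4R)-4-bromo-3,3-dimethyl-7-oxooctanoic acid | OC(=O)CC(C)(C)[C@H](Br)CCC(C)=O | intermediate
13 | (4R)-4-bromo-3,3-dimethyl-7-oxooctanoic 4-toluenesulfonic anhydride (not isolated) | Cc1ccc(cc1)S(=O)(=O)OC(=O)CC(C)(C)[C@H](Br)CCC(C)=O | intermediate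
14 | (1R,3R,6S)-3-bromo-2,2,6-trimethyl-7-oxabicyclo[4.2.0]octan-8-one | O=C1[C@@H]2C(C)(C)[C@H](Br)CC[C@]2(C)O1 | intermediate
15 | (1S,2S,4R)-4-bromo-2-(hydroxymethyl)-1,3,3-trimethylcyclohexan-1-ol | OC[C@@H]1C(C)(C)[C@H](Br)CC[C@]1(C)O | intermediate
16 | (1R,3R,6S)-3-bromo-6-hydroxy-2,2,6-trimethylcyclohexane-1-carbaldehyde | O=C[C@@H]1C(C)(C)[C@H](Br)CC[C@]1(C)O | intermediate
17 | (1R,3R,6S)-3-bromo-2,2,6-trimethyl-6-(triethylsilyloxy)cyclohexane-1-carbaldehyde | O=C[C@@H]1C(C)(C)[C@H](Br)CC[C@]1(C)O[Si](CC)(CC)CC | intermediate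
18 | {[(1S,2R,4R)-4-bromo-2-ethenyl-1,3,3-trimethylcyclohexyl]oxy}triethylsilane | C=C[C@@H]1C(C)(C)[C@H](Br)CC[C@]1(C)O[Si](CC)(CC)CC | intermediate
19 | geranyl acetate | CC(=O)OC/C=C(\C)CCC=C(C)C | starting material
20 | secondary ozonide of the C6=C7 bond of 19 (not isolated) | CC(=O)OC/C=C(\C)CCC1OOC(C)(C)O1 | intermediate
21 | (2E)-3-methyl-6-oxohex-2-en-1-yl acetate | CC(=O)OC/C=C(\C)CCC=O | intermediate
22 | (2E)-3-methylhept-2-en-6-yn-1-ol | OC/C=C(\C)CCC#C | intermediate
23 | O,C-dilithio derivative of 22 (not isolated) | [Li]OC/C=C(\C)CCC#C[Li] | intermediate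
24 | (2E)-3-methyloct-2-en-6-yn-1-ol | OC/C=C(\C)CCC#CC | intermediate
25 | C7-zirconated (E)-alkenylzirconocene chloride, O-zirconated at C1, Cp drawn σ-bound (not isolated) | Cl[Zr](C1C=CC=C1)(C1C=CC=C1)OC/C=C(\C)CC/C=C(\C)[Zr](Cl)(C1C=CC=C1)C1C=CC=C1 | intermediate
26 | (2E,6E)-7-iodo-3-methylocta-2,6-dien-1-ol | OC/C=C(\C)CC/C=C(\C)I | intermediate
27 | (2E,6E)-7-iodo-3-methylocta-2,6-dien-1-yl acetate | CC(=O)OC/C=C(\C)CC/C=C(\C)I | intermediate
28 | 9-{2-[(1R,3R,6S)-3-bromo-2,2,6-trimethyl-6-(triethylsilyloxy)cyclohexyl]ethyl}-9-borabicyclo[3.3.1]nonane (not isolated) | B1(CC[C@@H]2C(C)(C)[C@H](Br)CC[C@]2(C)O[Si](CC)(CC)CC)C3CCCC1CCC3 | intermediate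
29 | (2E,6E)-9-[(1R,3R,6S)-3-bromo-2,2,6-trimethyl-6-(triethylsilyloxy)cyclohexyl]-3,7-dimethylnona-2,6-dien-1-yl acetate | CC(=O)OC/C=C(\C)CC/C=C(\C)CC[C@@H]1C(C)(C)[C@H](Br)CC[C@]1(C)O[Si](CC)(CC)CC | intermediate
30 | (6S,7S)-6,7-epoxide of 29 | CC(=O)OC/C=C(\C)CC[C@@H]1O[C@@]1(C)CC[C@@H]2C(C)(C)[C@H](Br)CC[C@]2(C)O[Si](CC)(CC)CC | intermediate
31 | (6S,7S)-epoxy allylic alcohol (30 without acetyl) | OC/C=C(\C)CC[C@@H]1O[C@@]1(C)CC[C@@H]2C(C)(C)[C@H](Br)CC[C@]2(C)O[Si](CC)(CC)CC | intermediate
32 | (2E,6R,7S)-6-bromo-9-[(1R,3R,6S)-3-bromo-2,2,6-trimethyl-6-(triethylsilyloxy)cyclohexyl]-3,7-dimethylnon-2-ene-1,7-diol | OC/C=C(\C)CC[C@@H](Br)[C@](C)(CC[C@@H]1C(C)(C)[C@H](Br)CC[C@]1(C)O[Si](CC)(CC)CC)O | intermediate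
33 | (2R,3R,6R,7S)-6-bromo-9-[(1R,3R,6S)-3-bromo-2,2,6-trimethyl-6-(triethylsilyloxy)cyclohexyl]-2,3-epoxy-3,7-dimethylnonane-1,7-diol | OC[C@H]1O[C@]1(C)CC[C@@H](Br)[C@](C)(CC[C@@H]2C(C)(C)[C@H](Br)CC[C@]2(C)O[Si](CC)(CC)CC)O | intermediate
34 | (1R)-1-[(2S,5R,6S)-5-bromo-6-{2-[(1R,3R,6S)-3-bromo-2,2,6-trimethyl-6-(triethylsilyloxy)cyclohexyl]ethyl}-2,6-dimethyloxan-2-yl]ethane-1,2-diol | OC[C@@H](O)[C@]1(C)CC[C@@H](Br)[C@](C)(CC[C@@H]2C(C)(C)[C@H](Br)CC[C@]2(C)O[Si](CC)(CC)CC)O1 | intermediate
35 | {[(1S,2R,4R)-4-bromo-2-{2-[(2S,3R,6S)-3-bromo-6-ethenyl-2,6-dimethyloxan-2-yl]ethyl}-1,3,3-trimethylcyclohexyl]oxy}triethylsilane | C=C[C@]1(C)CC[C@@H](Br)[C@](C)(CC[C@@H]2C(C)(C)[C@H](Br)CC[C@]2(C)O[Si](CC)(CC)CC)O1 | intermediate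
36 | (1S,2R,4R)-4-bromo-2-{2-[(2S,3R,6S)-3-bromo-6-ethenyl-2,6-dimethyloxan-2-yl]ethyl}-1,3,3-trimethylcyclohexan-1-ol (CNP0244533.1) | C=C[C@]1(C)CC[C@@H](Br)[C@](C)(CC[C@@H]2C(C)(C)[C@H](Br)CC[C@]2(C)O)O1 | target

Total step count: 26. Longest linear sequence: 21 steps (steps 1–13, then 19–26). The vinyl iodide branch takes 5 steps (14–18).

Steps most likely to fail

1. Step 9.
- Risk: bond formation at C10, wedged between the quaternary C15 and a ketone carbon, may be slow. The activated acid could then be lost to intramolecular displacement of the C14 bromide or to ketene-type self-condensation. A catalyst face that opposes the chair preference would also erode diastereoselection.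
- Fallback: this sets out from 12 and replaces Lewis-base catalysis by a substrate-controlled metal enolate. DCC/DMAP coupling with thiophenol gives S-phenyl (4R)-4-bromo-3,3-dimethyl-7-oxooctanethioate F1.
- Soft enolisation of F1 with MgBr2·OEt2 and i-Pr2NEt in CH2Cl2 enolises only the thioester. The magnesium-bridged aldolate keeps the C11 oxygen next to C9 in the same Br-equatorial chair. Expulsion of thiophenolate (the thiol ester enolate–ketone route to β-lactones) returns to the route at 14.

2. Step 22.
- Risk: bromide may attack the tertiary C7 in competition with C6, or the epoxide may rearrange under Lewis acid. Either would spoil the regiochemistry of the opening.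
- Fallback: this sets out from 29 and installs bromine electrophilically. NBS in aqueous 1,2-dimethoxyethane at 0 °C adds Br and OH anti across the E C6=C7 bond, with water at the tertiary C7, and spares the acetate-deactivated C2=C3 bond.
- Regiochemistry and relative configuration are then secure but facial control is given up. The products are the (6R,7S)-bromohydrin acetate F2 and its (6S,7R) diastereomer F3, which are separated by chromatography.
- i-Bu2AlH in CH2Cl2 at −78 °C removes the acetate from F2 without base-induced epoxide closure and returns to the route at 32.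

3. Step 6.
- Risk: the triflate may be lost before coupling through participation of the ester carbonyl (lactonisation with loss of the tert-butyl group). It may also be consumed by elimination across the vicinal bromo-triflate unit.
- Fallback: this sets out from 5, made as in step 4, and avoids any substitution next to bromine. 1-(Triphenylphosphoranylidene)propan-2-one is added to the cold reaction mixture in place of NaBH4.
- The Wittig olefination with this stabilised ylide gives tert-butyl (4R,5E)-4-bromo-3,3-dimethyl-7-oxooct-5-enoate F4. Diimide, generated from 2-nitrobenzenesulfonohydrazide in CH2Cl2–MeOH at rt, saturates C12=C13 without hydrogenolysis of the allylic C–Br bond and without forming an enolate. This returns to the route at 11.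

Further compounds
F1 | step 9 | S-phenyl (4R)-4-bromo-3,3-dimethyl-7-oxooctanethioate | O=C(CC(C)(C)[C@H](Br)CCC(C)=O)Sc1ccccc1
F2 | step 22 | (2E,6R,7S)-6-bromo-9-[(1R,3R,6S)-3-bromo-2,2,6-trimethyl-6-(triethylsilyloxy)cyclohexyl]-7-hydroxy-3,7-dimethylnon-2-en-1-yl acetate | CC(=O)OC/C=C(\C)CC[C@@H](Br)[C@](C)(CC[C@@H]1C(C)(C)[C@H](Br)CC[C@]1(C)O[Si](CC)(CC)CC)O
F3 | step 22 | (2E,6S,7R)-6-bromo-9-[(1R,3R,6S)-3-bromo-2,2,6-trimethyl-6-(triethylsilyloxy)cyclohexyl]-7-hydroxy-3,7-dimethylnon-2-en-1-yl acetate | CC(=O)OC/C=C(\C)CC[C@H](Br)[C@@](C)(CC[C@@H]1C(C)(C)[C@H](Br)CC[C@]1(C)O[Si](CC)(CC)CC)O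
F4 | step 6 | tert-butyl (4R,5E)-4-bromo-3,3-dimethyl-7-oxooct-5-enoate | CC(C)(C)OC(=O)CC(C)(C)[C@H](Br)/C=C/C(C)=O
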